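**Strategy**

The side chain's isolated cis double bond C12'=C13' (side-chain atoms numbered from ring carbon C2) is traced back to a terminal alkyne, and the n-octyl group on C13' to oct-1-ene. In the last step a silver carbene catalyst unites B-octyl-9-BBN with the alkyne of (R)-6-methyl-2-(tridec-12-ynyl)-2,3-dihydro-4H-pyran-4-one: an alkynylborate forms, octyl shifts from boron to C13' anti to an incoming proton, and protodeboration leaves the Z-alkene. One operation thus forges the C13'–C14' bond and sets the olefin geometry, with no semihydrogenation and no strong base near the dihydropyranone ring (O1, C2–C6). The alkyne precursor comes from a titanium–BINOL hetero-Diels–Alder reaction of tetradec-13-ynal, which sets C2.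

Key step: step 5

Assumption: (S)-BINOL is taken to direct the diene to the Si face of an unbranched aldehyde, as it does for allyl nucleophiles under titanium–BINOL catalysis; the other ligand enantiomer would be used if the sense proved opposite.

**Route**

Step 1
Reactants: 1 12-bromododecan-1-ol; 2 lithium acetylide–ethylenediamine complex
Product: 3 tetradec-13-yn-1-ol
Conditions: LiC≡CH·H2NCH2CH2NH2 (3 equiv), DMSO, 10 °C → rt; aq. NH4Cl
Reagents that add atoms: none
Why: SN2 alkylation of lithium acetylide by the primary bromide in DMSO should proceed cleanly, the free hydroxyl only consuming one extra equivalent of base and returning on work-up.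

Step 2
Reactants: 3 tetradec-13-yn-1-ol
Product: 4 tetradec-13-ynal
Conditions: TEMPO (10 mol %), PhI(OAc)2 (1.1 equiv), CH2Cl2, rt
Reagents that add atoms: none
Why: the oxoammonium-mediated (TEMPO/PhI(OAc)2) oxidation of a primary alcohol stops at the aldehyde in the absence of water and should leave the terminal alkyne untouched.

Step 3
Reactants: 5 (E)-4-methoxypent-3-en-2-one
Product: 6 (E)-4-methoxy-2-(trimethylsilyloxy)penta-1,3-diene
Conditions: LiN(iPr)2, THF, −78 °C; Me3SiCl, −78 °C → rt; non-aqueous work-up, distillation
Reagents that add atoms: chlorotrimethylsilane, C[Si](C)(C)Cl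
Why: kinetic deprotonation of the methyl ketone (α' position) should give the cross-conjugated lithium enolate, whose O-silylation (silyl enol ether formation) delivers the 1-alkoxy-3-siloxy diene.

Step 4
Reactants: 4 tetradec-13-ynal; 6 (E)-4-methoxy-2-(trimethylsilyloxy)penta-1,3-diene
Product: 8 (R)-6-methyl-2-(tridec-12-yn-1-yl)-2,3-dihydro-4H-pyran-4-one, via silyl aldol adduct 7 (not isolated)
Conditions: (S)-BINOL (20 mol %), Ti(OiPr)4 (10 mol %), CF3CO2H (cat.), 4 Å MS, Et2O, −20 °C; then CF3CO2H, CH2Cl2, 0 °C
Reagents that add atoms: none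
Why: this is a catalytic asymmetric hetero-Diels–Alder reaction in its stepwise Mukaiyama aldol/cyclisation form, in which the chiral titanium–BINOL Lewis acid should direct C1 of the diene to the Si face of the aldehyde (setting C2 as R) and acid then closes the ring by 6-endo addition–elimination of the oxygen onto the β-methoxy enone with loss of methanol.

Step 5
Reactants: 8 (R)-6-methyl-2-(tridec-12-yn-1-yl)-2,3-dihydro-4H-pyran-4-one; 9 oct-1-ene; 10 9-borabicyclo[3.3.1]nonane
Product: 14 (R)-2-[(12Z)-henicos-12-en-1-yl]-6-methyl-2,3-dihydro-4H-pyran-4-one, via B-octyl-9-BBN 11 (not isolated), via alkynylborate 12 (not isolated), via alkenylborane 13 (not isolated)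
Conditions: oct-1-ene (1.6 equiv), 9-BBN (1.5 equiv), THF, 0 °C → rt; then 8, (IPr)AgOAc (5 mol %), MeOH (3 equiv), 1,4-dioxane, 60 °C (IPr = 1,3-bis(2,6-diisopropylphenyl)imidazol-2-ylidene)
Reagents that add atoms: none
Why: Hydroboration of oct-1-ene gives B-octyl-9-BBN; the silver acetate carbene complex metallates the terminal alkyne, the silver acetylide adds to boron to give an alkynylborate, protonation of this at C12' triggers a 1,2-metallate shift of the octyl group from boron to C13', and the resulting alkenylborane is protodeborylated by methanol with retention. The closest known reaction type is the silver-catalysed anti-Markovnikov hydroalkylation of terminal alkynes with B-alkyl-9-BBN reagents, a catalytic relative of Zweifel-type borate rearrangements. No ring is closed and no stereocentre is formed, and C2 is not touched. The Z geometry is required and should be secured by the anti relationship of the incoming proton and the migrating octyl group in the borate, followed by stereoretentive C–B protonolysis. Octyl must migrate in preference to the cage B–C bonds, which the poor migratory aptitude of the 9-BBN bridgehead carbons should secure. The vinylogous ester should be spared because the slight excess of octene leaves no B–H, trialkylboranes do not add to a β,β-disubstituted enone in the absence of oxygen, and the near-neutral medium gives no reason to expect retro-oxa-Michael opening at C2.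

**Compound list**

1 | 12-bromododecan-1-ol | OCCCCCCCCCCCCBr | starting material
2 | lithium acetylide–ethylenediamine complex | [Li+].[C-]#C.NCCN | starting material
3 | tetradec-13-yn-1-ol | C#CCCCCCCCCCCCCO | intermediate
4 | tetradec-13-ynal | C#CCCCCCCCCCCCC=O | intermediate
5 | (E)-4-methoxypent-3-en-2-one | CO/C(C)=C/C(C)=O | starting material
6 | (E)-4-methoxy-2-(trimethylsilyloxy)penta-1,3-diene | CO/C(C)=C/C(=C)O[Si](C)(C)C | intermediate
7 | (2E,6R)-2-methoxy-6-(trimethylsilyloxy)nonadec-2-en-18-yn-4-one (silyl aldol adduct) | C#CCCCCCCCCCCC[C@@H](O[Si](C)(C)C)CC(=O)/C=C(\C)OC | intermediate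
8 | (R)-6-methyl-2-(tridec-12-yn-1-yl)-2,3-dihydro-4H-pyran-4-one | C#CCCCCCCCCCCC[C@@H]1CC(=O)C=C(C)O1 | intermediate
9 | oct-1-ene | C=CCCCCCC | starting material
10 | 9-borabicyclo[3.3.1]nonane (9-BBN, used as its dimer or THF solution) | B1C2CCCC1CCC2 | starting material
11 | 9-octyl-9-borabicyclo[3.3.1]nonane (B-octyl-9-BBN) | CCCCCCCCB1C2CCCC1CCC2 | intermediate
12 | (IPr)Ag+ salt of 9-octyl-9-{13-[(2R)-6-methyl-4-oxo-3,4-dihydro-2H-pyran-2-yl]tridec-1-yn-1-yl}-9-boratabicyclo[3.3.1]nonane (alkynylborate) | CCCCCCCC[B-]1(C#CCCCCCCCCCCC[C@@H]2CC(=O)C=C(C)O2)C2CCCC1CCC2.[Ag]C1=[N+](c2c(C(C)C)cccc2C(C)C)C=CN1c1c(C(C)C)cccc1C(C)C | intermediate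
13 | (R)-2-[(12Z)-13-(9-borabicyclo[3.3.1]nonan-9-yl)henicos-12-en-1-yl]-6-methyl-2,3-dihydro-4H-pyran-4-one (alkenylborane) | CCCCCCCC/C(=C\CCCCCCCCCCC[C@@H]1CC(=O)C=C(C)O1)B2C3CCCC2CCC3 | intermediate
14 | (R)-2-[(12Z)-henicos-12-en-1-yl]-6-methyl-2,3-dihydro-4H-pyran-4-one | CCCCCCCC/C=C\CCCCCCCCCCC[C@@H]1CC(=O)C=C(C)O1 | target

**Count**

Total steps: 5. Longest linear sequence: 4 steps (steps 1, 2, 4, 5); step 3 prepares the diene in a side branch.

**Steps most likely to fail, with fallbacks**

Step 5. The dihydropyranone may suffer 1,2-reduction by residual borane or base-induced ring opening with erosion at C2. A cage B–C bond may migrate in place of octyl, or the protodeboration may not be fully stereoretentive. The fallback makes the same C13'–C14' bond before the ring exists and returns to the route at target 14. It sets out from alkynol 3: double deprotonation (n-BuLi, 2.1 equiv, THF/DMPU, −78 → 0 °C) and alkylation of the acetylide with 1-bromooctane should give docos-13-yn-1-ol F1. Semihydrogenation (H2, Pd/CaCO3/Pb(OAc)2, quinoline, hexane) should give (Z)-docos-13-en-1-ol F2, and TEMPO/PhI(OAc)2 oxidation (Z)-docos-13-enal F3. Under the conditions of step 4 with diene 6, F3 should pass through (2E,6R,18Z)-2-methoxy-6-(trimethylsilyloxy)heptacosa-2,18-dien-4-one F4 and close to 14.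

Step 4. The methyl-bearing diene may add with insufficient facial selectivity under titanium–BINOL catalysis, or may be hydrolysed faster than it adds. The fallback replaces catalyst control by a separable auxiliary-controlled aldol; it sets out from aldehyde 4 and returns at 8. The titanium enolate of (R)-3-acetyl-4-benzyl-1,3-thiazolidine-2-thione (TiCl4, iPr2NEt, CH2Cl2, −78 °C; auxiliary enantiomer chosen on the chelated chair model) should add to 4 to give (R)-1-[(R)-4-benzyl-2-thioxo-1,3-thiazolidin-3-yl]-3-hydroxyhexadec-15-yn-1-one F5, purified from its diastereomer by chromatography. Displacement of the auxiliary with MeNHOMe·HCl/imidazole should give (R)-3-hydroxy-N-methoxy-N-methylhexadec-15-ynamide F6. Excess prop-1-ynylmagnesium bromide (THF, 0 °C) should give (R)-6-hydroxynonadeca-2,18-diyn-4-one F7. Brønsted-acid 6-endo-dig oxa-Michael cyclisation (cat. CF3SO3H, CH2Cl2) then closes the ring to 8.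

Step 1. The strongly basic acetylide in DMSO may eliminate HBr from the bromide or move the new triple bond into the chain. The fallback uses a silyl-capped acetylide that cannot isomerise, then unmasks it; it sets out from 1 and returns at 3. Lithium (trimethylsilyl)acetylide (2.2 equiv, from ethynyltrimethylsilane and n-BuLi; THF/DMPU, −78 °C → rt) should give 14-(trimethylsilyl)tetradec-13-yn-1-ol F8, and K2CO3 in MeOH removes the silyl group to give 3.

Further compounds
F1 | step 5 | docos-13-yn-1-ol | CCCCCCCCC#CCCCCCCCCCCCCO
F2 | step 5 | (Z)-docos-13-en-1-ol | CCCCCCCC/C=C\CCCCCCCCCCCCO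
F3 | step 5 | (Z)-docos-13-enal | CCCCCCCC/C=C\CCCCCCCCCCCC=O
F4 | step 5 | (2E,6R,18Z)-2-methoxy-6-(trimethylsilyloxy)heptacosa-2,18-dien-4-one | CCCCCCCC/C=C\CCCCCCCCCCC[C@@H](O[Si](C)(C)C)CC(=O)/C=C(\C)OC
F5 | step 4 | (R)-1-[(R)-4-benzyl-2-thioxo-1,3-thiazolidin-3-yl]-3-hydroxyhexadec-15-yn-1-one | C#CCCCCCCCCCCC[C@@H](O)CC(=O)N1[C@H](Cc2ccccc2)CSC1=S
F6 | step 4 | (R)-3-hydroxy-N-methoxy-N-methylhexadec-15-ynamide | C#CCCCCCCCCCCC[C@@H](O)CC(=O)N(C)OC
F7 | step 4 | (R)-6-hydroxynonadeca-2,18-diyn-4-one | C#CCCCCCCCCCCC[C@@H](O)CC(=O)C#CC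
F8 | step 1 | 14-(trimethylsilyl)tetradec-13-yn-1-ol | C[Si](C)(C)C#CCCCCCCCCCCCCO
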